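7.12 M⁻¹ is the figure to carry from the red and violet runs: the concentration penalty, the rise in reciprocal target yield per unit of [substrate] charged at equal time and equal [coupling partner], averaged over the readings at 6.00 h, 8.00 h and 10.0 h.

| flask | substrate | coupling partner | remark | time |
|---|---|---|---|---|
| red | 0.099 M | 1.5 M | run made earlier |  |
| violet | 0.36 M | 1.5 M | run made earlier |  |
| east | 0.30 M | 1.50 M |  | 10 h |
| south-east | 0.080 M | 1.50 M |  | 6.0 h |

- red (time / h: target / %): 1.33: 5; 3.00: 16; 4.00: 21; 6.00: 29; 8.00: 37; 10.0: 41
- violet (time / h: target / %): 0.500: 2; 1.50: 5; 3.00: 11; 4.00: 14; 6.00: 21; 8.00: 18; 10.0: 26

(standard deviation of a reading: 1.5 percentage points)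

- the flask that ends with the higher amount of target, in percent of the substrate charged, or "neither" when 2 percentage points or less lies between them (east / south-east / neither)
- final target, as a percentage of the substrate charged, in east
- final target, as a percentage of the substrate charged, in south-east

- a species is counted by the substrate in it: one side product counts as two
- on the list of suspects stand: substrate + coupling partner <-> intermediate; intermediate <-> target + by-product; substrate + intermediate -> side product; target <-> isomer of the product

A second-order loss integrates in closed form: at fixed time the reciprocal of the surviving fraction climbs linearly with the charge. I assume the target yield behaves the same way, and it does fall with charge, from 41% in red to 26% in violet at 10.0 h. The average keeps the low 18% of violet at 8.00 h beside its neighbours.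

Start from red at the asked time and add the penalty for the change in [substrate]. My reckoning gives east 25.8% and south-east 30.2%. That is a gap of 4.4 percentage points, wider than the margin, so I would name south-east.

The forecast stands higher on east and differs in its choice: 28.5% for east, 30.3% for south-east, and neither, in its words “The gap is about 2 points, which is borderline”.

The flasks give 25.4% in east and 31.6% in south-east, so the answer is south-east.

    substrate + coupling partner ⇌ intermediate (K = 0.780 M⁻¹, k = 0.258 M⁻¹ h⁻¹)
    intermediate ⇌ target + by-product (K = 0.180 M, k = 0.246 h⁻¹)
    substrate + intermediate → side product (k = 1.22 M⁻¹ h⁻¹)
    target ⇌ isomer of the product (K = 0.100, k = 0.229 h⁻¹)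

Without substrate + intermediate → side product, south-east minus east becomes −1.6 points. Now take the penalty to a further flask, the charge of south-east left for 10.0 h. The red run, free of scatter, stands at 40.4% at that time, and moving [substrate] from 0.099 M to 0.080 M with the penalty gives 42.7%. The simulated flask gives 42.8%.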